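## Retrosynthetic overview
1. The target comes from a late C6 angelate (Yamaguchi) and a C3 ketone (DMP oxidation of the C3 alcohol). The α‑methylene is installed by Eschenmoser methylenation of the saturated trans‑fused 8,12‑lactone.
2. The 10‑membered carbocycle and the γ‑lactone form together in one step: SmI2 ketyl–enoate cyclisation of a C8 aldehyde onto a C7=C11 enoate (C7–C8 bond, then lactonisation).
3. C1/C10 (syn) are set by Brown (Z)‑crotylboration of a C1 aldehyde. That aldehyde comes from C3 by allylation/ozonolysis, and the terminal vinyl is later turned into the C8 aldehyde by an anti‑Markovnikov Wacker oxidation.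
4. C4 comes from (R)‑linalyl acetate. Its prenyl arm becomes the C7 aldehyde, and proline α‑aminoxylation with in‑situ Wittig sets C6 and supplies the enoate. Its vinyl arm becomes the C3 aldehyde.

Numbering below is germacrane numbering: ring C1–C10, C11 α‑carbon, C12 lactone C=O, C13 methylene, C14 Me on C10, C15 Me on C4.

Assumptions:
- (R)‑Linalyl acetate is commercially available.
- D‑Proline is taken to give the 6S aminoxy aldehyde.
- The (−)‑Ipc2B reagents are taken to give 3S and 1R,10R. If the opposite sense is obtained, use the enantiomeric catalyst or reagent.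
- The macrocyclisation is assumed to favour the natural trans‑fused diastereomer.

## Route

**Step 1**
Reactants: 1 (R)‑linalyl acetate
Product: 2 epoxide of the 6,7‑alkene
Conditions: mCPBA (1.0 equiv), NaHCO3, CH2Cl2, 0 °C
Reagents that add atoms: mCPBA, OOC(=O)c1cccc(Cl)c1 (O)
Why: Prilezhaev epoxidation is selective for the electron‑rich trisubstituted alkene over the acetate‑deactivated vinyl. C4 is untouched, and the epoxide epimers are irrelevant because that carbon is excised next.

**Step 2**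
Reactants: 2
Product: 3 (4R)‑4‑acetoxy‑4‑methylhex‑5‑enal
Conditions: H5IO6, Et2O/THF, rt
Reagents that add atoms: water, O (epoxide hydration)
Why: Periodic acid hydrates the epoxide and cleaves the diol (Malaprade) to the C7 aldehyde, releasing acetone. No stereocentre is touched.

**Step 3**
Reactants: 3, 4 nitrosobenzene, 5 ethyl (triphenylphosphoranylidene)acetate
Product: 6 ethyl (2E,4S,6R)‑6‑acetoxy‑6‑methyl‑4‑(phenylaminooxy)octa‑2,7‑dienoate
Conditions: 4 (1.2 equiv), D‑proline (20 mol%), MeCN, −20 °C; then 5, rt (one pot)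
Reagents that add atoms: 4, O=Nc1ccccc1; 5, CCOC(=O)C=P(c1ccccc1)(c1ccccc1)c1ccccc1
Why: Enamine‑catalysed nitroso‑aldol (O‑selective α‑aminoxylation) sets C6 (S) under catalyst control, overriding the remote C4. The aminoxy aldehyde is trapped at once by Wittig olefination to the E‑enoate (C7=C11), which avoids epimerisation.

**Step 4**
Reactants: 6
Product: 7 ethyl (2E,4S,6R)‑6‑acetoxy‑4‑hydroxy‑6‑methylocta‑2,7‑dienoate
Conditions: CuSO4·5H2O (10 mol%), MeOH, rt
Reagents that add atoms: none (PhN=NPh is the by‑product)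
Why: Cu(II) promotes N–O cleavage of the O‑aryl‑hydroxylamine ether (disproportionation), freeing the alcohol with retention at C6.

**Step 5**
Reactants: 7
Product: 8 C6 TBS ether
Conditions: TBSCl, imidazole, DMF, rt
Reagents that add atoms: TBSCl, CC(C)(C)[Si](C)(C)Cl
Why: Silylation of the secondary alcohol protects it for the later steps (SmI2, methylenation).

**Step 6**
Reactants: 8
Product: 9 C3 aldehyde (ethyl (2E,4S,6R)‑6‑acetoxy‑4‑TBSO‑6‑methyl‑7‑oxohept‑2‑enoate)
Conditions: O3 (1 equiv), CH2Cl2, −78 °C; then Me2S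
Reagents that add atoms: ozone, [O-][O+]=O (aldehyde O)
Why: Ozonolysis cleaves the terminal vinyl much faster than the electron‑poor enoate. C4 is unchanged (R).

**Step 7**
Reactants: 9, 10 (−)‑B‑allyldiisopinocampheylborane
Product: 11 homoallylic alcohol (C3 S)
Conditions: 10, Et2O, −78 °C; then NaBO3·4H2O, THF/H2O
Reagents that add atoms: 10, C=CCB(C1CC2CC(C2(C)C)C1C)C1CC2CC(C2(C)C)C1C (allyl group)
Why: Allylboration proceeds through a chair TS, and the Ipc2B reagent controls C3. C3 is later oxidised, so it only needs to be a single epimer. The buffered perborate work‑up avoids cleaving or migrating the acetate.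

**Step 8**
Reactants: 11
Product: 12 C3 TES ether
Conditions: TESOTf, 2,6‑lutidine, CH2Cl2, −78 °C
Reagents that add atoms: TESOTf, CC[Si](CC)(CC)OS(=O)(=O)C(F)(F)F
Why: The vicinal acetate/alcohol is locked as a silyl ether, which prevents acyl migration and protects C3 for the crotylation.

**Step 9**
Reactants: 12
Product: 13 C1 aldehyde (β‑silyloxy aldehyde)
Conditions: O3, CH2Cl2, −78 °C; then Me2S
Reagents that add atoms: ozone, [O-][O+]=O
Why: Selective cleavage of the terminal allyl alkene gives the aldehyde needed for crotylation.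

**Step 10**
Reactants: 13, 14 (Z)‑crotyl‑(−)‑Ipc2B (from cis‑2‑butene, KOtBu/nBuLi, (−)‑Ipc2BOMe, BF3·OEt2)
Product: 15 syn homoallylic alcohol (1R,10R)
Conditions: 14, THF/Et2O, −78 °C; then NaBO3·4H2O, THF/H2O
Reagents that add atoms: 14, C/C=C\CB(C1CC2CC(C2(C)C)C1C)C1CC2CC(C2(C)C)C1C (crotyl group)
Why: Brown crotylboration. The Z‑crotylborane reacts through a closed chair TS to give the syn relationship of C1‑OH and C10‑Me, and the Ipc2B reagent sets both centres at once under reagent control.

**Step 11**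
Reactants: 15, 16 methyl triflate
Product: 17 C1 methyl ether
Conditions: 16, 2,6‑di‑tert‑butyl‑4‑methylpyridine, CH2Cl2, rt
Reagents that add atoms: 16, COS(=O)(=O)C(F)(F)F (CH3)
Why: O‑Methylation with a non‑nucleophilic base is done now, while no ketone is present. A β‑methoxy ketone would eliminate under basic methylation.

**Step 12**
Reactants: 17
Product: 18 C8 aldehyde
Conditions: PdCl2(PhCN)2, CuCl2, AgNO2 (10 mol% each), O2, t‑BuOH/MeNO2, rt
Reagents that add atoms: O2, O=O (aldehyde O)
Why: Nitrite‑modified Wacker oxidation is anti‑Markovnikov‑selective and converts the terminal vinyl to the C8 aldehyde. The enoate, esters and silyl ethers are tolerated.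

**Step 13**
Reactants: 18
Product: 19 saturated trans‑fused 8,12‑lactone (3‑O‑TES, 6‑O‑TBS, 4‑OAc, 1‑OMe 11,13‑dihydrogermacran‑8,12‑olide)
Conditions: SmI2 (2.5 equiv), HMPA, t‑BuOH, THF, 0.003 M (syringe pump), −78 → 0 °C
Reagents that add atoms: none (EtOH is lost on lactonisation)
Why: The ketyl radical at C8 adds to the β‑carbon (C7) of the enoate, closing the ten‑membered ring (10‑exo). The Sm alkoxide then lactonises onto the ester. The C7/C8 trans relationship and the C6/C10/C1 relationship are assumed to be controlled by the transannular conformation and a Felkin‑type anti attack relative to the C6 OTBS. C3 must still be an alcohol because SmI2 would reductively cleave the α‑acetoxy ketone.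

**Step 14**
Reactants: 19, 20 Eschenmoser's salt
Product: 21 α‑methylene lactone
Conditions: LiHMDS, THF, −78 °C; then 20; then MeI; then DBU, CH2Cl2
Reagents that add atoms: 20, C=[N+](C)C.[I-] (CH2); MeI and DBU leave no atoms
Why: Lactone enolate Mannich aminomethylation, then quaternisation and E1cB elimination give the exocyclic C11=C13. C11 is not a stereocentre in the product.

**Step 15**
Reactants: 21
Product: 22 C3 alcohol
Conditions: PPTS, MeOH/CH2Cl2, 0 °C → rt
Reagents that add atoms: none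
Why: The primary‑like TES ether is cleaved under mild acid while the hindered C6 TBS ether remains.

**Step 16**
Reactants: 22
Product: 23 C3 ketone
Conditions: DMP, NaHCO3, CH2Cl2, rt
Reagents that add atoms: none
Why: Dess–Martin oxidation of the hindered secondary alcohol gives the α‑acetoxy, β‑methoxy ketone. The α‑methylene lactone survives.

**Step 17**
Reactants: 23
Product: 24 C6 alcohol
Conditions: HF·pyridine, pyridine, THF, rt
Reagents that add atoms: none
Why: Buffered fluoride removes the TBS group. Basic fluoride (TBAF) is avoided because it could eliminate the β‑OMe.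

**Step 18**
Reactants: 24, 25 angelic acid
Product: 26 target
Conditions: 2,4,6‑Cl3C6H2COCl, Et3N, THF; then 24, DMAP, toluene, rt (Yamaguchi)
Reagents that add atoms: 25, OC(=O)/C(C)=C\C (angeloyl)
Why: The mixed anhydride acylates the C6 alcohol with retention of the Z‑alkene geometry. Low temperature limits isomerisation to the tiglate.

## Compound list
1 | (R)‑linalyl acetate, (3R)‑3,7‑dimethylocta‑1,6‑dien‑3‑yl acetate | C=C[C@](C)(OC(C)=O)CCC=C(C)C | starting material
2 | (3R)‑5‑(3,3‑dimethyloxiran‑2‑yl)‑3‑methylpent‑1‑en‑3‑yl acetate (epoxide epimers) | C=C[C@](C)(OC(C)=O)CCC1OC1(C)C | intermediate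
3 | (4R)‑4‑acetoxy‑4‑methylhex‑5‑enal | C=C[C@](C)(OC(C)=O)CCC=O | intermediate
4 | nitrosobenzene | O=Nc1ccccc1 | starting material
5 | ethyl (triphenylphosphoranylidene)acetate | CCOC(=O)C=P(c1ccccc1)(c1ccccc1)c1ccccc1 | starting material
6 | ethyl (2E,4S,6R)‑6‑acetoxy‑6‑methyl‑4‑(phenylaminooxy)octa‑2,7‑dienoate | C=C[C@](C)(OC(C)=O)C[C@H](ONc1ccccc1)/C=C/C(=O)OCC | intermediate
7 | ethyl (2E,4S,6R)‑6‑acetoxy‑4‑hydroxy‑6‑methylocta‑2,7‑dienoate | C=C[C@](C)(OC(C)=O)C[C@H](O)/C=C/C(=O)OCC | intermediate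
8 | C6 TBS ether of 7 | C=C[C@](C)(OC(C)=O)C[C@H](O[Si](C)(C)C(C)(C)C)/C=C/C(=O)OCC | intermediate
9 | ethyl (2E,4S,6R)‑6‑acetoxy‑4‑TBSO‑6‑methyl‑7‑oxohept‑2‑enoate | O=C[C@](C)(OC(C)=O)C[C@H](O[Si](C)(C)C(C)(C)C)/C=C/C(=O)OCC | intermediate
10 | (−)‑B‑allyldiisopinocampheylborane (Ipc stereo omitted) | C=CCB(C1CC2CC(C2(C)C)C1C)C1CC2CC(C2(C)C)C1C | starting material (reagent)
11 | C3 (S) homoallylic alcohol (deca‑2,9‑dienoate) | C=CC[C@H](O)[C@](C)(OC(C)=O)C[C@H](O[Si](C)(C)C(C)(C)C)/C=C/C(=O)OCC | intermediate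
12 | C3 TES ether of 11 | C=CC[C@H](O[Si](CC)(CC)CC)[C@](C)(OC(C)=O)C[C@H](O[Si](C)(C)C(C)(C)C)/C=C/C(=O)OCC | intermediate
13 | C1 aldehyde (9‑oxonon‑2‑enoate) | O=CC[C@H](O[Si](CC)(CC)CC)[C@](C)(OC(C)=O)C[C@H](O[Si](C)(C)C(C)(C)C)/C=C/C(=O)OCC | intermediate
14 | (Z)‑crotyl‑(−)‑Ipc2B, from cis‑2‑butene C/C=C\C (Ipc stereo omitted) | C/C=C\CB(C1CC2CC(C2(C)C)C1C)C1CC2CC(C2(C)C)C1C | starting material (reagent)
15 | syn homoallylic alcohol (1R,10R) | C=C[C@@H](C)[C@H](O)C[C@H](O[Si](CC)(CC)CC)[C@](C)(OC(C)=O)C[C@H](O[Si](C)(C)C(C)(C)C)/C=C/C(=O)OCC | intermediate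
16 | methyl triflate | COS(=O)(=O)C(F)(F)F | starting material (reagent)
17 | C1 methyl ether | C=C[C@@H](C)[C@H](OC)C[C@H](O[Si](CC)(CC)CC)[C@](C)(OC(C)=O)C[C@H](O[Si](C)(C)C(C)(C)C)/C=C/C(=O)OCC | intermediate
18 | C8 aldehyde (12‑oxododec‑2‑enoate) | O=CC[C@@H](C)[C@H](OC)C[C@H](O[Si](CC)(CC)CC)[C@](C)(OC(C)=O)C[C@H](O[Si](C)(C)C(C)(C)C)/C=C/C(=O)OCC | intermediate
19 | saturated trans‑fused 8,12‑olide (3‑OTES, 6‑OTBS, 4‑OAc, 1‑OMe) | O=C1O[C@@H]2C[C@@H](C)[C@H](OC)C[C@H](O[Si](CC)(CC)CC)[C@](C)(OC(C)=O)C[C@H](O[Si](C)(C)C(C)(C)C)[C@H]2C1 | intermediate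
20 | Eschenmoser's salt | C=[N+](C)C.[I-] | starting material (reagent)
21 | α‑methylene lactone (3‑OTES, 6‑OTBS) | C=C1C(=O)O[C@@H]2C[C@@H](C)[C@H](OC)C[C@H](O[Si](CC)(CC)CC)[C@](C)(OC(C)=O)C[C@H](O[Si](C)(C)C(C)(C)C)[C@@H]12 | intermediate
22 | C3 alcohol (6‑OTBS) | C=C1C(=O)O[C@@H]2C[C@@H](C)[C@H](OC)C[C@H](O)[C@](C)(OC(C)=O)C[C@H](O[Si](C)(C)C(C)(C)C)[C@@H]12 | intermediate
23 | C3 ketone (6‑OTBS) | C=C1C(=O)O[C@@H]2C[C@@H](C)[C@H](OC)CC(=O)[C@](C)(OC(C)=O)C[C@H](O[Si](C)(C)C(C)(C)C)[C@@H]12 | intermediate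
24 | C6 alcohol | C=C1C(=O)O[C@@H]2C[C@@H](C)[C@H](OC)CC(=O)[C@](C)(OC(C)=O)C[C@H](O)[C@@H]12 | intermediate
25 | angelic acid ((Z)‑2‑methylbut‑2‑enoic acid) | OC(=O)/C(C)=C\C | starting material
26 | target | C=C1C(=O)O[C@@H]2C[C@@H](C)[C@H](OC)CC(=O)[C@](C)(OC(C)=O)C[C@H](OC(=O)/C(C)=C\C)[C@@H]12 | target

## Totals
Total steps: 18. Longest linear sequence: 18 steps (1 → 26).

Three steps most likely to fail:
1. **Step 13 (SmI2 macrocyclisation):** yield and C7/C8 diastereocontrol in the ten‑membered ring are uncertain.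
2. **Step 7 (allylboration of the α‑acetoxy aldehyde):** acetate 1,2‑migration or low dr is possible. Fallback: Wacker‑oxidise 1 to the methyl ketone, then run an Ipc2B boron aldol with (R)‑4‑silyloxy‑2‑methylbutanal (from 2‑methylsuccinate). This avoids the free C3 carbinol beside the tertiary acetate.
3. **Step 14 (LiHMDS methylenation of the acetate‑ and silyl‑bearing macrolactone):** base sensitivity is the concern. Fallback: trap the Sm(III) enolate generated in step 13 directly with Eschenmoser's salt (then MeI/DBU), which removes the separate strong‑base step.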